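**Plan**
- Retrosynthesis: the O1–C2 bond of ring C is cut first (invertive Mitsunobu etherification), the C2–O bond is traced back to a C2–B bond (retentive oxidation), and C2–C1' and C3–C4 are then cut together in one three-component coupling of an aryllithium, vinylboronic pinacol ester and a ring-A benzylic bromide.
- Enabling feature: C2–C3 is a two-carbon link in which C2 carries ring B and a heteroatom and C3 carries the ring-A benzylic carbon C4. A vinylboronate acquires exactly this pattern when an aryl group shifts from boron to its α-carbon while a carbon electrophile is attached to its β-carbon.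
- Forward: ring A is elaborated to its MOM-protected benzylic bromide (three steps), the coupling assembles the whole C6–C3–C6 chain at once, and acetal cleavage, C–B oxidation and closure of ring C follow. Rings A and B are bought; ring C forms last.
- Stereochemistry: C2 is set as the (R)-boronate by the chiral palladium catalyst, passes to the (R)-carbinol with retention and becomes (2S) through the invertive ring closure.

Key step: step 4

Assumption: the antipode of the MandyPhos ligand that leads to the (R)-boronate cannot be deduced from the achiral partners. It is to be fixed in one pilot run (oxidation and comparison with carbinol made by the transfer-hydrogenation sequence described among the fallbacks), and the mirror-image ligand is used if the sense proves opposite.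

Step 1
Reactants: 1 2-hydroxy-3,4-dimethoxybenzaldehyde
Product: 2 3,4-dimethoxy-2-(methoxymethoxy)benzaldehyde
Conditions: NaH, MOMCl, DMF, 0 °C → rt
Reagents that add atoms: chloromethyl methyl ether (MOMCl), COCCl
Why: Williamson-type O-alkylation of the phenoxide masks the only acidic proton as a MOM acetal that later tolerates the aryllithium-derived borate and zerovalent palladium; the aldehyde has no enolisable hydrogen and is untouched.

Step 2
Reactants: 2 3,4-dimethoxy-2-(methoxymethoxy)benzaldehyde
Product: 3 [3,4-dimethoxy-2-(methoxymethoxy)phenyl]methanol
Conditions: NaBH4, MeOH, 0 °C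
Reagents that add atoms: none
Why: Borohydride reduction of the aryl aldehyde should give the benzylic alcohol, with acetal and aryl ethers inert.

Step 3
Reactants: 3 [3,4-dimethoxy-2-(methoxymethoxy)phenyl]methanol
Product: 4 1-(bromomethyl)-3,4-dimethoxy-2-(methoxymethoxy)benzene
Conditions: CBr4, PPh3, CH2Cl2, 0 °C
Reagents that add atoms: carbon tetrabromide, BrC(Br)(Br)Br
Why: The Appel reaction converts the primary benzylic alcohol into the bromide under neutral conditions that spare the acid-labile acetal; the labile bromide is passed through a short silica plug and used at once.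

Step 4
Reactants: 5 5-bromo-1,2,3-trimethoxybenzene; 6 vinylboronic acid pinacol ester; 4 1-(bromomethyl)-3,4-dimethoxy-2-(methoxymethoxy)benzene
Product: 9 (R)-2-[3-(3,4-dimethoxy-2-(methoxymethoxy)phenyl)-1-(3,4,5-trimethoxyphenyl)propyl]-4,4,5,5-tetramethyl-1,3,2-dioxaborolane, via 3,4,5-trimethoxyphenyllithium 7 (not isolated), via lithium pinacolato(3,4,5-trimethoxyphenyl)(vinyl)borate 8 (not isolated)
Conditions: 5, t-BuLi (2 equiv), Et2O, −78 °C; 6, −78 °C → rt; solvent exchange to THF; Pd(OAc)2 (3 mol%), (Sp,Sp)-MandyPhos (3.6 mol%), KOTf (2 equiv), 4 (1 equiv relative to 1.2 equiv of 8, slow addition), THF, rt → 40 °C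
Reagents that add atoms: none
Why: Proposed new method: Pd(OAc)2 and the ferrocenyl diphosphine give zerovalent palladium, which adds oxidatively to the benzylic C–Br bond of 4; KOTf removes bromide to leave a cationic benzyl complex of divalent palladium whose η3-to-η1 slip opens a site for the vinyl group of 8, the aryl group then shifts from boron to the α-carbon anti to palladium while the Pd–C(β) bond forms, and reductive elimination joins C3 to C4. The closest known reaction type is the enantioselective palladium-catalysed conjunctive cross-coupling of aryl(vinyl)boron ate complexes with aryl or alkenyl triflates and halides (with an alkali triflate as halide scavenger) and its nickel-catalysed variant with alkyl iodides; a benzylic bromide has not been used as the electrophile. No ring closes in this step. The only new stereocentre, C2, is controlled by the chiral diphosphine, which selects the face of the palladium-bound alkene to which the aryl group migrates, since both partners are achiral. The step needs the metallate shift to outrun direct aryl transfer from boron to palladium, β-hydride elimination and uncatalysed alkylation of 8: the unhindered vinyl group binds readily, the electron-rich aryl group without ortho substituents migrates well, the benzyl ligand has no β-hydrogen, the phenol is masked so that no proton quenches 8, and slow addition of 4 at low temperature keeps the racemic background path down.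

Step 5
Reactants: 9 (R)-2-[3-(3,4-dimethoxy-2-(methoxymethoxy)phenyl)-1-(3,4,5-trimethoxyphenyl)propyl]-4,4,5,5-tetramethyl-1,3,2-dioxaborolane
Product: 10 (R)-2,3-dimethoxy-6-[3-(4,4,5,5-tetramethyl-1,3,2-dioxaborolan-2-yl)-3-(3,4,5-trimethoxyphenyl)propyl]phenol
Conditions: HCl (1.25 M in MeOH), THF, rt
Reagents that add atoms: none
Why: Acid-catalysed methanolysis of the phenolic MOM acetal (acetal exchange) is done while C2 still bears boron, because the pinacol boronate and the C–B bond withstand anhydrous acid and no ionisable benzylic C–O bond is present yet, so the stereocentre is not at risk.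

Step 6
Reactants: 10 (R)-2,3-dimethoxy-6-[3-(4,4,5,5-tetramethyl-1,3,2-dioxaborolan-2-yl)-3-(3,4,5-trimethoxyphenyl)propyl]phenol
Product: 11 (R)-6-[3-hydroxy-3-(3,4,5-trimethoxyphenyl)propyl]-2,3-dimethoxyphenol
Conditions: H2O2 (30% aq), NaOH (3 M aq), THF, 0 °C
Reagents that add atoms: hydrogen peroxide, OO
Why: Alkaline peroxide oxidation of the secondary boronate proceeds by 1,2-migration of C2 from boron to oxygen with retention, so the (R)-boronate should give the (R)-carbinol, the phenolate being a spectator at 0 °C.

Step 7
Reactants: 11 (R)-6-[3-hydroxy-3-(3,4,5-trimethoxyphenyl)propyl]-2,3-dimethoxyphenol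
Product: 12 (2S)-7,8,3',4',5'-pentamethoxyflavan
Conditions: PPh3, DIAD, THF, 0 °C → rt
Reagents that add atoms: none
Why: Intramolecular Mitsunobu etherification, in which the phenol displaces the benzylic oxyphosphonium in an SN2 6-exo-tet closure with inversion, should turn (R) into (2S); the 3,4,5-trimethoxyphenyl group stabilises a benzylic cation far less than a 4-alkoxyphenyl group, which limits ionisation at low temperature.

**Compound list**
1 | 2-hydroxy-3,4-dimethoxybenzaldehyde | COc1ccc(C=O)c(O)c1OC | starting material
2 | 3,4-dimethoxy-2-(methoxymethoxy)benzaldehyde | COCOc1c(C=O)ccc(OC)c1OC | intermediate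
3 | [3,4-dimethoxy-2-(methoxymethoxy)phenyl]methanol | COCOc1c(CO)ccc(OC)c1OC | intermediate
4 | 1-(bromomethyl)-3,4-dimethoxy-2-(methoxymethoxy)benzene | COCOc1c(CBr)ccc(OC)c1OC | intermediate
5 | 5-bromo-1,2,3-trimethoxybenzene | COc1cc(Br)cc(OC)c1OC | starting material
6 | vinylboronic acid pinacol ester (4,4,5,5-tetramethyl-2-vinyl-1,3,2-dioxaborolane) | C=CB1OC(C)(C)C(C)(C)O1 | starting material
7 | 3,4,5-trimethoxyphenyllithium | [Li]c1cc(OC)c(OC)c(OC)c1 | intermediate (not isolated)
8 | lithium pinacolato(3,4,5-trimethoxyphenyl)(vinyl)borate | [Li+].C=C[B-]1(c2cc(OC)c(OC)c(OC)c2)OC(C)(C)C(C)(C)O1 | intermediate (not isolated)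
9 | (R)-2-[3-(3,4-dimethoxy-2-(methoxymethoxy)phenyl)-1-(3,4,5-trimethoxyphenyl)propyl]-4,4,5,5-tetramethyl-1,3,2-dioxaborolane | COCOc1c(CC[C@@H](B2OC(C)(C)C(C)(C)O2)c3cc(OC)c(OC)c(OC)c3)ccc(OC)c1OC | intermediate
10 | (R)-2,3-dimethoxy-6-[3-(4,4,5,5-tetramethyl-1,3,2-dioxaborolan-2-yl)-3-(3,4,5-trimethoxyphenyl)propyl]phenol | COc1ccc(CC[C@@H](B2OC(C)(C)C(C)(C)O2)c3cc(OC)c(OC)c(OC)c3)c(O)c1OC | intermediate
11 | (R)-6-[3-hydroxy-3-(3,4,5-trimethoxyphenyl)propyl]-2,3-dimethoxyphenol | COc1ccc(CC[C@@H](O)c2cc(OC)c(OC)c(OC)c2)c(O)c1OC | intermediate
12 | (2S)-7,8,3',4',5'-pentamethoxyflavan | COc1cc([C@@H]2CCc3ccc(OC)c(OC)c3O2)cc(OC)c1OC | target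

**Count**
Total steps: 7. Longest linear sequence: 7 steps (1 → 12); 5 and 6 enter at step 4.

**Steps most likely to fail**

Step 4 (proposed new method). The benzylpalladium intermediate may take the aryl group directly from boron instead of triggering the metallate shift. The benzyl fragment may homocouple. The ate complex may be alkylated without the catalyst, which erodes the enantiomeric purity. Residual bromide may block alkene binding, and facial selectivity with a benzyl ligand may be poor.

The fallback uses known reactions only and sets out from 1. Claisen–Schmidt condensation of 1 with commercial 3,4,5-trimethoxyacetophenone (KOH, EtOH, rt, neutralised with AcOH) should give (E)-3-(2-hydroxy-3,4-dimethoxyphenyl)-1-(3,4,5-trimethoxyphenyl)prop-2-en-1-one F1. Hydrogenation of the alkene (H2, Pd/C, EtOAc, stopped after one equivalent) should give 3-(2-hydroxy-3,4-dimethoxyphenyl)-1-(3,4,5-trimethoxyphenyl)propan-1-one F2. Asymmetric transfer hydrogenation of the aryl ketone (RuCl(p-cymene)[(R,R)-TsDPEN], HCO2H/Et3N, rt) is expected, by analogy with acetophenone-type substrates, to give the (R)-carbinol, which is compound 11. The route is rejoined there for step 7, and steps 1 to 6 fall away.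

Step 3. The electron-rich benzylic bromide may ionise during isolation, with loss of the acetal through neighbouring-group participation or alkylation of a second arene ring.

The fallback sets out from 3. Treatment with MsCl, LiCl and 2,4,6-collidine in DMF at 0 °C should give 1-(chloromethyl)-3,4-dimethoxy-2-(methoxymethoxy)benzene F3, which ionises far less readily and can be chromatographed and stored. It then takes the place of 4 as the electrophile of step 4, oxidative addition of benzylic chlorides to zerovalent palladium being routine, and the route is rejoined at 9. The uncatalysed alkylation of 8 should also be slower with the chloride.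

Step 7. Ionisation of the activated benzylic oxyphosphonium may cause partial racemisation at C2, and elimination to the styrene may compete.

The fallback sets out from 11 and resets C2 under catalyst control. Oxidation of the benzylic alcohol (MnO2, CH2Cl2, rt) should give 3-(2-hydroxy-3,4-dimethoxyphenyl)-1-(3,4,5-trimethoxyphenyl)propan-1-one F2. Cyclodehydration (TsOH cat., toluene, reflux with removal of water) should give 7,8-dimethoxy-2-(3,4,5-trimethoxyphenyl)-4H-chromene F4. Asymmetric hydrogenation of the enol-ether double bond with a cationic iridium phosphine–oxazoline catalyst, [Ir(cod)(L*)][B(3,5-(CF3)2C6H3)4] under H2 in CH2Cl2, with the ligand antipode chosen for the (2S) product, returns to the route at 12.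

**Further compounds**
F1 | step 4 | (E)-3-(2-hydroxy-3,4-dimethoxyphenyl)-1-(3,4,5-trimethoxyphenyl)prop-2-en-1-one | COc1ccc(/C=C/C(=O)c2cc(OC)c(OC)c(OC)c2)c(O)c1OC
F2 | step 4 | 3-(2-hydroxy-3,4-dimethoxyphenyl)-1-(3,4,5-trimethoxyphenyl)propan-1-one | COc1ccc(CCC(=O)c2cc(OC)c(OC)c(OC)c2)c(O)c1OC
F3 | step 3 | 1-(chloromethyl)-3,4-dimethoxy-2-(methoxymethoxy)benzene | COCOc1c(CCl)ccc(OC)c1OC
F4 | step 7 | 7,8-dimethoxy-2-(3,4,5-trimethoxyphenyl)-4H-chromene | COc1cc(C2=CCc3ccc(OC)c(OC)c3O2)cc(OC)c1OC
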